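## Structural features

The target is a bicyclo[5.3.0]decane (hydroazulene). A seven-membered ring (C10–C1–C2–C3–C4–C5–C6) is trans-fused through the C6–C10 bond to a five-membered ring (C6–C7–C8–C9–C10), and C7 carries a (1Z,3E)-5-hydroxy-1,5-dimethylhexa-1,3-dienyl chain (C11–C15). Six stereocentres form two contiguous triads: C1 (acetoxy), C2 and C3 (trisubstituted epoxide) on the seven-membered ring, and C10 (methylated, quaternary), C6 and C7 around the ring fusion. The acetate, the epoxide oxygen, H-6 and the side chain all lie on the face opposite the C10 methyl group (called α here; the methyl face is β). The fragile groups are the epoxide next to an ester, the tertiary dienylic alcohol (ionisation, dehydration), the acetate (nucleophiles) and the C11=C12 alkene. That alkene is Z, with the ring carbon C7 and C13 cis, so an olefination of a C7 acetyl group would favour the wrong isomer. The real difficulty is the quaternary C10 beside the C6 stereocentre in a trans-fused five–seven system, together with oxygen at the neopentyl C1 anti to the methyl group. The key step uses the fact that C10 sits between C9 of the five-membered ring and the allylic C1 of the seven-membered ring, while C6 carries hydrogen next to a C7 that can hold a carbonyl group. That is the pattern left when a C10 cation takes C1 over from C6 and the resulting C6 cation is quenched by hydride from an oxygenated C7.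

## Logic of the disconnections

25 ⇒ 24. The acyl C–O bond at C1 is cut last, because an acetate would not survive the organolithium used before it. The forward step must acylate a hindered secondary alcohol and leave the tertiary C15 alcohol free.

24 ⇒ 23. The two C15–CH3 bonds are cut, so that the acid-labile dienyl carbinol appears only one step before the end. The forward step needs clean 1,2-addition to a dienoate without opening the epoxide.

23 ⇒ 21 (through 22). The C13=C14 bond is cut to a Z-allylic alcohol and a stabilised ylide, which gives the E geometry reliably. The forward step must oxidise only the primary allylic alcohol and trap the Z-enal before it isomerises.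

21 ⇒ 20. No skeletal bond is cut; C13 is taken back to the ester oxidation level, which is what the alkyne chemistry delivers.

20 ⇒ 19. The two epoxide C–O bonds are cut. The cis relation of the epoxide to the C1 oxygen is the signature of a hydroxyl-directed epoxidation, so the forward step needs the free 1α-alcohol and no other allylic alcohol in the molecule. This is why the side-chain carbinol is unveiled later.

19 ⇒ 18. The C1–H bond is cut to the enone. The forward step must deliver hydride to the β face next to the angular methyl group, so it is put under reagent control.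

18 ⇒ 17. The C11–CH3 bond is cut. Syn addition of methyl and hydrogen across an alkynoate gives exactly the Z-trisubstituted alkene, where an olefination would not. The forward step must be run cold so that the geometry holds and the enone is not attacked.

17 ⇒ 16. The C1 carbonyl is removed. C1 is the allylic methylene next to the CH end of the C2=C3 alkene, the position at which allylic oxidation gives a β-methyl enone. The demand is selectivity for C1 over C4 and the methyl group, on a substrate whose other functional group (an alkynoate) resists oxidation.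

16 ⇒ 14 (through 15). The C12–C13 bond is cut to an acetylide and a chloroformate.

14 ⇒ 13. The C11≡C12 bond is cut by one carbon to the aldehyde. The forward homologation must not disturb C7.

13 ⇒ 11 (through 12). The C7–C11 bond is cut to the C7 ketone. C7 is then set by equilibration of the aldehyde, trans to the C6–C5 bond. The forward olefination must outrun enolisation toward C6.

11 ⇒ 8 (through 9 and 10). The C8–C9 and C1–C10 bonds are cut together. This removes both rings of the bicycle, the quaternary C10 and the ring-fusion stereocentre C6, and leaves a monocyclic epoxide with two stereocentres. The forward cascade must open the epoxide at the primary C8, migrate C1 rather than C5, and end by hydride shift. The first ring closure is endo with respect to the epoxide, since C7 and C8 both end up in the ring.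

8 ⇒ 6 (through 7). The C8–O bond of the epoxide and the C7–H bond are cut to a chloromethyl ketone. The C7 configuration fixes the face on which hydride later reaches C6, and a methylide epoxidation of an aldehyde on C6 could not control it. It is therefore set by a catalyst-controlled ketone reduction.

6 ⇒ 5. The C7–C8 bond is cut to the ester. The forward step must add one carbon once and stop.

5 ⇒ 4. The C2=C3 bond is cut by ring-closing metathesis. This turns the ring stereocentre, which is stereogenic only through the position of the ring alkene, into an acyclic quaternary centre with four locally different groups.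

4 ⇒ 3. The two terminal C=CH2 bonds are cut to two ketones, one of which becomes the isopropenyl group (C10, C9).

3 ⇒ 1 + 2. The C5–C6 bond is cut to a conjugate addition. This puts the only catalyst-controlled C–C bond formation on an α-substituted β-keto ester, for which enantioselective addition to enones is established. A cycloaddition of isoprene to a 2-methylene-1,3-dicarbonyl compound was set aside: its two carbonyl groups are too alike for a C2-symmetric chelating catalyst to distinguish the faces, and that dienophile is unstable.

## Other disconnections considered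

Alternative 1: The cut runs through C5–C6 and C1–C10, two bonds on the cyclopentane and no ring. In the forward sense a vinyl group would be added under copper mediation to C6 of the silyloxy enone A1, anti to the silyl ether on C7. The C10 enolate would then be trapped by the (Z)-iodoenal A2 to give the fully substituted cyclopentanone A3.
- In its favour: conjugate addition followed by aldol trapping is an established reaction type. Both ring-fusion centres follow from the single stereocentre of A1. C1 arrives already oxygenated.
- Against it here: no ring is closed, so the seven-membered ring still has to be made by a separate C3–C4 closure on a crowded substrate. The C9 carbonyl has to be deleted. The C7 oxygen has to be exchanged for the carbon chain with control. C1 is formed as a mixture of epimers.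
- Comparison: on mechanism this plan is the better one, because each bond formation has close precedent. On oxygenation it is also better, because it needs no allylic oxidation at C1. On structure it equals the chosen plan in bonds and stereocentres made in the key step but closes no ring against two. On step economy it would be longer, because of the deoxygenation, the ring closure and the C7 exchange.

Alternative 2: The cut is the C7–C8 bond, made by contracting a six-membered ring. In the forward sense irradiation of the α-diazoketone A4 in an alcohol would expel nitrogen, C8 would shift to the carbene carbon C7, and the ketene would be trapped as the ester A5.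
- In its favour: the photochemical Wolff rearrangement is dependable. The C7 ester can be equilibrated to the α configuration. The C1 oxygen is present as a ketal.
- Against it here: the step only reshapes a ring. A4 itself needs a trans-fused six–seven system with the quaternary methyl group already in place, and then diazo transfer. The C3 methyl group and the C2=C3 alkene are still missing and would have to be grown from the C1 ketone.
- Comparison: on mechanism this plan is better than the chosen one. Its C7 ester is a better handle than the C7 ketone of the chosen plan, since it stands two steps further along. On structure it makes one bond and one stereocentre against two bonds, two rings and two stereocentres. On step economy it is clearly worse.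

Alternative 3: The cut runs through C6–C10 and C2–C3. In the forward sense base in a fluorinated alcohol would ionise the tertiary α-chloroketone A6 to the oxyallyl cation C10–C1–C2, which would add across the furan ring of A6 (C6 and C3) to give the oxygen-bridged tricycle A7.
- In its favour: both rings, two C–C bonds and the centres C10, C6 and C3 are formed at once. The C1 carbonyl and an α-oriented C3–O bond (a possible source of the epoxide oxygen) are installed. Intramolecular furan–oxyallyl (4+3) cycloaddition is a known reaction class.
- Against it here: facial control would rest on the C7 stereocentre acting through a three-atom tether. The tertiary chloride and the ketal are sensitive. The bridge would have to be opened at C6 with delivery of hydrogen with retention to reach the trans fusion, for which there is no simple method. The C4=C5 alkene is surplus.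
- Comparison: in complexity generated and in oxygenation pattern this plan is the better one. In precedent for the key event it is at least the equal of the chosen plan. It is worse in the endgame, where removal of the bridge decides the ring fusion. Its step economy would be comparable only if that opening could be solved.

Key step: step 6

Remarks before the steps:
- Locants throughout: C1 acetoxy carbon; C2, C3 epoxide carbons (methyl on C3); C4, C5; C6 ring-fusion CH; C7 side-chain carbon; C8, C9; C10 methylated ring-fusion carbon. The same locants are used for the monocyclic precursors. Bicyclic compounds are named as bicyclo[5.3.0]decanes with these locants. α is the face of H-6 and β the face of the C10 methyl group.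
- Assumption: the cupreidine-derived catalyst of step 1 is taken to give the S adduct. Its cupreine-derived pseudo-enantiomer is used if the sense of induction is the opposite.
- Assumption: in both CBS reductions the fully substituted carbon next to the carbonyl group (C6 in step 5, C10 in step 13) acts as the large group.

Step 1
Reactants: 1 ethyl 2-acetylpent-4-enoate; 2 but-3-en-2-one
Product: 3 ethyl (S)-2-acetyl-5-oxo-2-(prop-2-en-1-yl)hexanoate
Conditions: 9-O-(phenanthren-9-yl)cupreidine (10 mol%), CH2Cl2, –20 °C
Reagents that add atoms: none
Why: Enantioselective Michael addition of an α-substituted β-keto ester to an enone under bifunctional cinchona-alkaloid catalysis; the quinuclidine nitrogen forms the enolate ion pair, the phenolic hydroxyl binds the enone, and one enolate face is offered to 2, which sets the quaternary stereocentre (future C6).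

Step 2
Reactants: 3 ethyl (S)-2-acetyl-5-oxo-2-(prop-2-en-1-yl)hexanoate
Product: 4 ethyl (S)-5-methyl-2-(prop-2-en-1-yl)-2-(prop-1-en-2-yl)hex-5-enoate
Conditions: Ph3PCH3Br, KN(SiMe3)2, THF, 0 °C then 60 °C
Reagents that add atoms: methyltriphenylphosphonium bromide, C[P+](c1ccccc1)(c1ccccc1)c1ccccc1.[Br-]
Why: Twofold Wittig methylenation with an alkoxide-free ylide; the side-chain ketone reacts first and the hindered acetyl group on warming, the ester is left alone, and the quaternary centre has no α-hydrogen to lose.

Step 3
Reactants: 4 ethyl (S)-5-methyl-2-(prop-2-en-1-yl)-2-(prop-1-en-2-yl)hex-5-enoate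
Product: 5 ethyl (S)-4-methyl-1-(prop-1-en-2-yl)cyclohex-3-ene-1-carboxylate
Conditions: RuCl2(=CHPh)(H2IMes)(PCy3) (second-generation Grubbs catalyst, 2 mol%), CH2Cl2, 40 °C
Reagents that add atoms: none
Why: Ring-closing metathesis between the allyl group and the 1,1-disubstituted alkene of the other arm gives the trisubstituted cyclohexene; closure onto the isopropenyl group would need a four-membered ring or a tetrasubstituted cyclopentene, so the stereocentre should be carried over unchanged.

Step 4
Reactants: 5 ethyl (S)-4-methyl-1-(prop-1-en-2-yl)cyclohex-3-ene-1-carboxylate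
Product: 6 2-chloro-1-[(S)-4-methyl-1-(prop-1-en-2-yl)cyclohex-3-en-1-yl]ethan-1-one
Conditions: ICH2Cl, MeLi·LiBr, THF/Et2O, –78 °C; AcOH quench at –78 °C
Reagents that add atoms: chloroiodomethane, ClCI
Why: Homologation of the ester with the carbenoid LiCH2Cl generated in the presence of the substrate; the tetrahedral lithium alkoxide should persist at –78 °C and collapse to the chloromethyl ketone only on quench, which prevents a second addition.

Step 5
Reactants: 6 2-chloro-1-[(S)-4-methyl-1-(prop-1-en-2-yl)cyclohex-3-en-1-yl]ethan-1-one
Product: 8 (R)-2-[(S)-4-methyl-1-(prop-1-en-2-yl)cyclohex-3-en-1-yl]oxirane, via chlorohydrin 7 (not isolated)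
Conditions: (R)-1-methyl-3,3-diphenyltetrahydro-1H,3H-pyrrolo[1,2-c][1,3,2]oxazaborole ((R)-Me-CBS, 10 mol%), catecholborane, toluene, –78 to –40 °C; then 2 M NaOH, MeOH, 0 °C to rt
Reagents that add atoms: none
Why: CBS reduction with the quaternary C6 as the large group and CH2Cl as the small one, so that the (R)-catalyst should give the (R)-chlorohydrin and thereby set C7; catecholborane at low temperature leaves the three alkenes alone, and hydroxide then closes the epoxide by displacement at C8 without touching C7.

Step 6
Reactants: 8 (R)-2-[(S)-4-methyl-1-(prop-1-en-2-yl)cyclohex-3-en-1-yl]oxirane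
Product: 11 (3aR,8aR)-3a,6-dimethyl-3,3a,4,7,8,8a-hexahydroazulen-1(2H)-one (3,10β-dimethyl-6αH-bicyclo[5.3.0]dec-2-en-7-one), via spirocyclic cation 9 (not isolated), via ring-enlarged cation 10 (not isolated)
Conditions: Et2AlCl (1.5 equiv), CH2Cl2, –78 to –20 °C; aq. potassium sodium tartrate
Reagents that add atoms: none
Why: Proposed new method: Et2AlCl binds the epoxide oxygen and the terminal carbon C9 of the isopropenyl group attacks the primary carbon C8, which closes the five-membered ring C6–C7–C8–C9–C10 and leaves the tertiary cation 9 at C10; the closest known reaction types are the Lewis-acid epoxide–olefin cyclisation and the Wagner–Meerwein ring enlargement of spiro[4.5]decyl cations ended by the hydride shift of a semipinacol rearrangement. This first closure is endo for both partners (5-endo for the alkene, and endo for the epoxide because C7 and C8 both become ring members). The allylic carbon C1 then moves suprafacially from C6 to C10, so the seven-membered ring is closed by a 1,2-alkyl shift that enlarges the cyclohexene and gives the tertiary cation 10 at C6. A 1,2-hydride shift from the aluminium-alkoxide carbon C7 to C6 ends the cascade as the ketone. C10 is controlled by the configuration of C6 in 8, because C1 lies on the α face of the new cyclopentane and can arrive only on that face of C10, leaving the methyl group β. C6 is controlled by the configuration of C7 in 8, because the migrating hydrogen lies on the α face and so ends trans to the C10 methyl group. The step needs attack at C8 in preference to ionisation at C7, migration of C1 in preference to C5, and no participation or shift of the ring alkene; what should secure these are the five-membered transition state open only to C8, the better stabilisation of positive charge on the allylic C1 by the C2=C3 bond, and an alkylaluminium chloride that scavenges protons.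

Step 7
Reactants: 11 3,10β-dimethyl-6αH-bicyclo[5.3.0]dec-2-en-7-one
Product: 12 7-(methoxymethylidene)-3,10β-dimethyl-6αH-bicyclo[5.3.0]dec-2-ene (E/Z mixture)
Conditions: Ph3P(CH2OMe)Cl, KN(SiMe3)2, THF, –78 to 0 °C (ketone added to the ylide)
Reagents that add atoms: (methoxymethyl)triphenylphosphonium chloride, COC[P+](c1ccccc1)(c1ccccc1)c1ccccc1.[Cl-]
Why: Wittig reaction of the cyclopentanone with methoxymethylenetriphenylphosphorane; inverse addition at low temperature lets olefination outrun enolisation toward C6, and once C7 is olefinic C6 can no longer epimerise.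

Step 8
Reactants: 12 7-(methoxymethylidene)-3,10β-dimethyl-6αH-bicyclo[5.3.0]dec-2-ene
Product: 13 3,10β-dimethyl-6αH-bicyclo[5.3.0]dec-2-ene-7α-carbaldehyde
Conditions: 1 M HCl, THF, rt; then K2CO3, MeOH, rt
Reagents that add atoms: water, O
Why: Acid hydrolysis of the enol ether to the aldehyde, then base equilibration at C7; the formyl group should settle on the α face, trans to the C6–C5 bond and away from the C10 methyl group, which is the configuration of the target.

Step 9
Reactants: 13 3,10β-dimethyl-6αH-bicyclo[5.3.0]dec-2-ene-7α-carbaldehyde
Product: 14 7α-ethynyl-3,10β-dimethyl-6αH-bicyclo[5.3.0]dec-2-ene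
Conditions: MeCOC(N2)P(O)(OMe)2, K2CO3, MeOH, 0 °C to rt
Reagents that add atoms: dimethyl (1-diazo-2-oxopropyl)phosphonate, CC(=O)C(=[N+]=[N-])P(=O)(OC)OC
Why: Seyferth–Gilbert homologation with the Ohira–Bestmann reagent adds C12 and gives the terminal alkyne; the carbonate medium keeps C7 at its thermodynamic α configuration until it is fixed.

Step 10
Reactants: 14 7α-ethynyl-3,10β-dimethyl-6αH-bicyclo[5.3.0]dec-2-ene
Product: 16 methyl 3-(3,10β-dimethyl-6αH-bicyclo[5.3.0]dec-2-en-7α-yl)prop-2-ynoate, via lithium acetylide 15 (not isolated)
Conditions: n-BuLi (1.05 equiv), THF, –78 °C; ClCO2Me, –78 to –20 °C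
Reagents that add atoms: methyl chloroformate, COC(=O)Cl
Why: Deprotonation of the terminal alkyne and acylation of the acetylide; one equivalent of base at low temperature avoids propargylic deprotonation at C7.

Step 11
Reactants: 16 methyl 3-(3,10β-dimethyl-6αH-bicyclo[5.3.0]dec-2-en-7α-yl)prop-2-ynoate
Product: 17 methyl 3-(3,10β-dimethyl-1-oxo-6αH-bicyclo[5.3.0]dec-2-en-7α-yl)prop-2-ynoate
Conditions: CrO3, 3,5-dimethylpyrazole (15 equiv each), CH2Cl2, –20 °C
Reagents that add atoms: chromium trioxide, O=[Cr](=O)=O
Why: Allylic oxidation with the CrO3–3,5-dimethylpyrazole complex; a trisubstituted cycloalkene is oxidised at the methylene next to its CH terminus (C1), giving the β-methyl enone, while the electron-poor alkynoate and its propargylic C7–H should be inert.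

Step 12
Reactants: 17 methyl 3-(3,10β-dimethyl-1-oxo-6αH-bicyclo[5.3.0]dec-2-en-7α-yl)prop-2-ynoate
Product: 18 methyl (Z)-3-(3,10β-dimethyl-1-oxo-6αH-bicyclo[5.3.0]dec-2-en-7α-yl)but-2-enoate
Conditions: Me2CuLi (1.3 equiv, from CuI and MeLi), THF, –78 °C; MeOH then aq. NH4Cl at –78 °C
Reagents that add atoms: lithium dimethylcuprate (made in the flask from methyllithium and CuI), [Li+].C[Cu-]C
Why: Syn carbocupration (conjugate addition) of the alkynoate and protonation at –78 °C place methyl and hydrogen cis, hence C7 and the ester cis (Z); the β,β-disubstituted enone is far less reactive toward the cuprate at this temperature.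

Step 13
Reactants: 18 methyl (Z)-3-(3,10β-dimethyl-1-oxo-6αH-bicyclo[5.3.0]dec-2-en-7α-yl)but-2-enoate
Product: 19 methyl (Z)-3-(1α-hydroxy-3,10β-dimethyl-6αH-bicyclo[5.3.0]dec-2-en-7α-yl)but-2-enoate
Conditions: (S)-1-methyl-3,3-diphenyltetrahydro-1H,3H-pyrrolo[1,2-c][1,3,2]oxazaborole ((S)-Me-CBS, 20 mol%), catecholborane, toluene, –78 °C
Reagents that add atoms: none
Why: CBS 1,2-reduction of the enone; with the quaternary C10 as the large group the (S)-catalyst should deliver hydride to the β face and give the 1α-alcohol, and reagent control is used because attack anti to the angular methyl group would give the epimer.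

Step 14
Reactants: 19 methyl (Z)-3-(1α-hydroxy-3,10β-dimethyl-6αH-bicyclo[5.3.0]dec-2-en-7α-yl)but-2-enoate
Product: 20 methyl (Z)-3-(2α,3α-epoxy-1α-hydroxy-3,10β-dimethyl-6αH-bicyclo[5.3.0]decan-7α-yl)but-2-enoate
Conditions: VO(acac)2 (5 mol%), t-BuOOH, CH2Cl2, 0 °C to rt
Reagents that add atoms: tert-butyl hydroperoxide, CC(C)(C)OO
Why: Vanadium-catalysed hydroxyl-directed epoxidation delivers oxygen to the face of C2=C3 that carries the C1 hydroxyl (α), as is general for cyclohept-2-enols, and so sets C2 and C3; the enoate is electron-poor, has no directing hydroxyl and should be left alone.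

Step 15
Reactants: 20 methyl (Z)-3-(2α,3α-epoxy-1α-hydroxy-3,10β-dimethyl-6αH-bicyclo[5.3.0]decan-7α-yl)but-2-enoate
Product: 21 (Z)-3-(2α,3α-epoxy-1α-hydroxy-3,10β-dimethyl-6αH-bicyclo[5.3.0]decan-7α-yl)but-2-en-1-ol
Conditions: i-Bu2AlH (3.5 equiv), CH2Cl2, –78 °C; aq. potassium sodium tartrate
Reagents that add atoms: none
Why: Low-temperature DIBAL reduction of the conjugated ester to the (Z)-allylic alcohol; at –78 °C the trisubstituted epoxide and the alkene geometry should be unaffected.

Step 16
Reactants: 21 (Z)-3-(2α,3α-epoxy-1α-hydroxy-3,10β-dimethyl-6αH-bicyclo[5.3.0]decan-7α-yl)but-2-en-1-ol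
Product: 23 methyl (2E,4Z)-5-(2α,3α-epoxy-1α-hydroxy-3,10β-dimethyl-6αH-bicyclo[5.3.0]decan-7α-yl)hexa-2,4-dienoate, via enal 22 (not isolated)
Conditions: MnO2 (10 equiv), Ph3P=CHCO2Me (1.3 equiv), CH2Cl2, rt
Reagents that add atoms: methyl (triphenylphosphoranylidene)acetate, COC(=O)C=P(c1ccccc1)(c1ccccc1)c1ccccc1
Why: Tandem oxidation–Wittig reaction; MnO2 oxidises only the primary allylic alcohol (the C1 alcohol is no longer allylic) and the stabilised ylide traps the Z-enal at once to give the E alkene C13=C14, which keeps the enal from isomerising.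

Step 17
Reactants: 23 methyl (2E,4Z)-5-(2α,3α-epoxy-1α-hydroxy-3,10β-dimethyl-6αH-bicyclo[5.3.0]decan-7α-yl)hexa-2,4-dienoate
Product: 24 (3E,5Z)-6-(2α,3α-epoxy-1α-hydroxy-3,10β-dimethyl-6αH-bicyclo[5.3.0]decan-7α-yl)-2-methylhepta-3,5-dien-2-ol
Conditions: MeLi (5 equiv), THF, –78 to –40 °C; aq. NH4Cl
Reagents that add atoms: methyllithium, [Li]C
Why: Double 1,2-addition of methyllithium to the ester gives the tertiary alcohol; the C1 hydroxyl is carried as its lithium alkoxide, which is cis to the epoxide and cannot open it from the back, and the epoxide itself is inert to MeLi at low temperature.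

Step 18
Reactants: 24 (3E,5Z)-6-(2α,3α-epoxy-1α-hydroxy-3,10β-dimethyl-6αH-bicyclo[5.3.0]decan-7α-yl)-2-methylhepta-3,5-dien-2-ol
Product: 25 (1S,2S,3R,6S,7R,10S)-2,3-epoxy-7-[(2Z,4E)-6-hydroxy-6-methylhepta-2,4-dien-2-yl]-3,10-dimethylbicyclo[5.3.0]decan-1-yl acetate (CNP0265175.1)
Conditions: Ac2O, pyridine, DMAP (cat.), CH2Cl2, 0 °C to rt
Reagents that add atoms: acetic anhydride, CC(=O)OC(C)=O
Why: DMAP-catalysed acetylation of the secondary C1 alcohol; the tertiary C15 alcohol should not acylate under these conditions, and the buffered medium protects the epoxide and the dienyl carbinol.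

Compound list

1 | ethyl 2-acetylpent-4-enoate (racemic) | CCOC(=O)C(CC=C)C(C)=O | starting material
2 | but-3-en-2-one | CC(=O)C=C | starting material
3 | ethyl (S)-2-acetyl-5-oxo-2-(prop-2-en-1-yl)hexanoate | C=CC[C@@](CCC(C)=O)(C(C)=O)C(=O)OCC | intermediate
4 | ethyl (S)-5-methyl-2-(prop-2-en-1-yl)-2-(prop-1-en-2-yl)hex-5-enoate | C=CC[C@@](CCC(C)=C)(C(C)=C)C(=O)OCC | intermediate
5 | ethyl (S)-4-methyl-1-(prop-1-en-2-yl)cyclohex-3-ene-1-carboxylate | CC1=CC[C@@](CC1)(C(C)=C)C(=O)OCC | intermediate
6 | 2-chloro-1-[(S)-4-methyl-1-(prop-1-en-2-yl)cyclohex-3-en-1-yl]ethan-1-one | CC1=CC[C@@](CC1)(C(C)=C)C(=O)CCl | intermediate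
7 | (R)-2-chloro-1-[(S)-4-methyl-1-(prop-1-en-2-yl)cyclohex-3-en-1-yl]ethan-1-ol | CC1=CC[C@@](CC1)(C(C)=C)[C@@H](O)CCl | intermediate (not isolated)
8 | (R)-2-[(S)-4-methyl-1-(prop-1-en-2-yl)cyclohex-3-en-1-yl]oxirane | CC1=CC[C@@](CC1)(C(C)=C)[C@@H]2CO2 | intermediate
9 | spirocyclic tertiary cation at C10, C7 oxygen as chlorodiethylaluminate (zwitterion) | CC1=CC[C@@]2(CC1)[C+](C)CC[C@@H]2O[Al-](CC)(CC)Cl | intermediate (not isolated)
10 | ring-enlarged tertiary cation at C6, C7 oxygen as chlorodiethylaluminate (zwitterion) | CC1=CC[C@@]2(C)CC[C@H](O[Al-](CC)(CC)Cl)[C+]2CC1 | intermediate (not isolated)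
11 | (3aR,8aR)-3a,6-dimethyl-3,3a,4,7,8,8a-hexahydroazulen-1(2H)-one (3,10β-dimethyl-6αH-bicyclo[5.3.0]dec-2-en-7-one, trans-fused) | O=C1CC[C@]2(C)CC=C(C)CC[C@@H]12 | intermediate
12 | 7-(methoxymethylidene)-3,10β-dimethyl-6αH-bicyclo[5.3.0]dec-2-ene (E/Z mixture) | COC=C1CC[C@]2(C)CC=C(C)CC[C@@H]12 | intermediate
13 | 3,10β-dimethyl-6αH-bicyclo[5.3.0]dec-2-ene-7α-carbaldehyde | C1C=C(C)CC[C@H]2[C@H](C=O)CC[C@]12C | intermediate
14 | 7α-ethynyl-3,10β-dimethyl-6αH-bicyclo[5.3.0]dec-2-ene | C1C=C(C)CC[C@H]2[C@H](C#C)CC[C@]12C | intermediate
15 | lithium acetylide of 14 | C1C=C(C)CC[C@H]2[C@H](C#C[Li])CC[C@]12C | intermediate (not isolated)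
16 | methyl 3-(3,10β-dimethyl-6αH-bicyclo[5.3.0]dec-2-en-7α-yl)prop-2-ynoate | C1C=C(C)CC[C@H]2[C@H](C#CC(=O)OC)CC[C@]12C | intermediate
17 | methyl 3-(3,10β-dimethyl-1-oxo-6αH-bicyclo[5.3.0]dec-2-en-7α-yl)prop-2-ynoate | O=C1C=C(C)CC[C@H]2[C@H](C#CC(=O)OC)CC[C@]12C | intermediate
18 | methyl (Z)-3-(3,10β-dimethyl-1-oxo-6αH-bicyclo[5.3.0]dec-2-en-7α-yl)but-2-enoate | O=C1C=C(C)CC[C@H]2[C@H](/C(C)=C\C(=O)OC)CC[C@]12C | intermediate
19 | methyl (Z)-3-(1α-hydroxy-3,10β-dimethyl-6αH-bicyclo[5.3.0]dec-2-en-7α-yl)but-2-enoate | O[C@@H]1C=C(C)CC[C@H]2[C@H](/C(C)=C\C(=O)OC)CC[C@]12C | intermediate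
20 | methyl (Z)-3-(2α,3α-epoxy-1α-hydroxy-3,10β-dimethyl-6αH-bicyclo[5.3.0]decan-7α-yl)but-2-enoate | O[C@@H]1[C@@H]2O[C@]2(C)CC[C@H]2[C@H](/C(C)=C\C(=O)OC)CC[C@]12C | intermediate
21 | (Z)-3-(2α,3α-epoxy-1α-hydroxy-3,10β-dimethyl-6αH-bicyclo[5.3.0]decan-7α-yl)but-2-en-1-ol | O[C@@H]1[C@@H]2O[C@]2(C)CC[C@H]2[C@H](/C(C)=C\CO)CC[C@]12C | intermediate
22 | (Z)-3-(2α,3α-epoxy-1α-hydroxy-3,10β-dimethyl-6αH-bicyclo[5.3.0]decan-7α-yl)but-2-enal | O[C@@H]1[C@@H]2O[C@]2(C)CC[C@H]2[C@H](/C(C)=C\C=O)CC[C@]12C | intermediate (not isolated)
23 | methyl (2E,4Z)-5-(2α,3α-epoxy-1α-hydroxy-3,10β-dimethyl-6αH-bicyclo[5.3.0]decan-7α-yl)hexa-2,4-dienoate | O[C@@H]1[C@@H]2O[C@]2(C)CC[C@H]2[C@H](/C(C)=C\C=C\C(=O)OC)CC[C@]12C | intermediate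
24 | (3E,5Z)-6-(2α,3α-epoxy-1α-hydroxy-3,10β-dimethyl-6αH-bicyclo[5.3.0]decan-7α-yl)-2-methylhepta-3,5-dien-2-ol | O[C@@H]1[C@@H]2O[C@]2(C)CC[C@H]2[C@H](/C(C)=C\C=C\C(C)(C)O)CC[C@]12C | intermediate
25 | (1S,2S,3R,6S,7R,10S)-2,3-epoxy-7-[(2Z,4E)-6-hydroxy-6-methylhepta-2,4-dien-2-yl]-3,10-dimethylbicyclo[5.3.0]decan-1-yl acetate (CNP0265175.1) | CC(=O)O[C@@H]1[C@@H]2O[C@]2(C)CC[C@H]2[C@H](/C(C)=C\C=C\C(C)(C)O)CC[C@]12C | target

Step count and risk

Total: 18 steps. Longest linear sequence: 18 steps (from 1 and 2 to 25); the route has no convergent branch.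

Step 6 (key step, carries the label). The most likely failure is opening of the activated epoxide at C7 rather than C8, with a 1,2-shift of the isopropenyl group, a ring carbon or hydride from the neighbouring centres, because a primary carbon is a poor electrophile for a π-nucleophile and the closure is 5-endo. Capture of C8 by chloride, loss of a proton from the C10 cation before C1 migrates, and migration of C5 in place of C1 are further ways for the cascade to leave its course. The fallback keeps the disconnection but takes out the unprecedented event, the attack of an alkene on a primary epoxide carbon. It uses only established reaction types and leaves only a protic Wagner–Meerwein ring enlargement ended by a pinacol-type hydride shift, which is still without precedent on this molecule. It sets out from 5 and returns at 11. Reduction of 5 with LiAlH4 gives [(S)-4-methyl-1-(prop-1-en-2-yl)cyclohex-3-en-1-yl]methanol F1, and Dess–Martin oxidation gives (S)-4-methyl-1-(prop-1-en-2-yl)cyclohex-3-ene-1-carbaldehyde F2. Asymmetric allylboration with (–)-B-allyldiisopinocampheylborane (attack on the Si face) should give (S)-1-[(S)-4-methyl-1-(prop-1-en-2-yl)cyclohex-3-en-1-yl]but-3-en-1-ol F3, with the same spatial arrangement at C7 as in 8. Ring-closing metathesis of the terminal alkene with the isopropenyl group closes the cyclopentene and gives (1S,5S)-4,8-dimethylspiro[4.5]deca-3,7-dien-1-ol F4. Protonation of its C9=C10 bond (BF3·OEt2 or catalytic CF3SO3H, CH2Cl2, –78 °C) generates the same C10 cation as in the cascade, from which ring enlargement and the hydride shift should lead to 11.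

Step 1. The risk is insufficient facial discrimination in the C–C bond formation, because the donor is acyclic and its two arms (allyl and the incoming oxobutyl chain) are similar; the quaternary centre cannot be corrected later. The fallback replaces catalyst control by auxiliary control. It sets out from 1 and returns at 3. Condensation of 1 with (R)-1-phenylethylamine gives ethyl (Z)-3-{[(R)-1-phenylethyl]amino}-2-(prop-2-en-1-yl)but-2-enoate F5. Conjugate addition of this chiral enamino ester to 2 (neat or with ZnCl2) should give ethyl (S)-5-oxo-2-{1-[(R)-1-phenylethyl]iminoethyl}-2-(prop-2-en-1-yl)hexanoate F6, and hydrolysis with aqueous acetic acid gives 3. The antipodal amine is used if the sense of induction is the reverse.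

Step 7. The risk is enolisation of the ketone toward C6 by the basic ylide, followed by reprotonation to the cis-fused ketone, because C6–H is α to the carbonyl and the cis ring fusion may be the more stable one. The fallback avoids any equilibrating base at the ketone stage. It sets out from 11 and returns at 13. Kinetic deprotonation at C8 (LiN(i-Pr)2, –78 °C) and trapping with PhNTf2 give 3,10β-dimethyl-6αH-bicyclo[5.3.0]deca-2,7-dien-7-yl trifluoromethanesulfonate F7. Methoxycarbonylation (Pd(OAc)2, PPh3, CO, MeOH, Et3N) gives methyl 3,10β-dimethyl-6αH-bicyclo[5.3.0]deca-2,7-diene-7-carboxylate F8. Conjugate reduction (Mg, MeOH) and equilibration (NaOMe) give methyl 3,10β-dimethyl-6αH-bicyclo[5.3.0]dec-2-ene-7α-carboxylate F9, and i-Bu2AlH at –78 °C gives 13.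

Step 11. The risk is oxidation at C4 or at the C3 methyl group in place of C1, or incomplete conversion, because C1 is a neopentyl position shielded by the C10 quaternary centre. The fallback fixes the regiochemistry by mechanism instead of by preference. It sets out from 14 and returns at 17. Epoxidation of 14 with mCPBA gives 2α,3α-epoxy-7α-ethynyl-3,10β-dimethyl-6αH-bicyclo[5.3.0]decane F10; either epoxide face serves. Opening at the secondary C2 with PhSeNa gives 7α-ethynyl-3,10β-dimethyl-2β-(phenylselanyl)-6αH-bicyclo[5.3.0]decan-3α-ol F11. Oxidation with H2O2 and selenoxide elimination, which can only go toward C1, give 7α-ethynyl-3,10β-dimethyl-6αH-bicyclo[5.3.0]dec-1-en-3α-ol F12. Oxidative 1,3-transposition with pyridinium chlorochromate gives 7α-ethynyl-3,10β-dimethyl-6αH-bicyclo[5.3.0]dec-2-en-1-one F13. Oxidative methoxycarbonylation of the terminal alkyne (PdCl2, CuCl2, NaOAc, CO, MeOH) gives 17.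

Step 13. The risk is hydride delivery to the α face, with substrate control overriding the catalyst, because the β face of the C1 carbonyl is flanked by the angular methyl group; the directed epoxidation would then place the epoxide on the wrong face as well. The fallback accepts substrate control and inverts. It sets out from 18 and returns at 19. Luche reduction (NaBH4, CeCl3, MeOH) would give methyl (Z)-3-(1β-hydroxy-3,10β-dimethyl-6αH-bicyclo[5.3.0]dec-2-en-7α-yl)but-2-enoate F14. Mitsunobu inversion with 4-nitrobenzoic acid (PPh3, diisopropyl azodicarboxylate) gives methyl (Z)-3-[3,10β-dimethyl-1α-(4-nitrobenzoyloxy)-6αH-bicyclo[5.3.0]dec-2-en-7α-yl]but-2-enoate F15, and methanolysis (K2CO3, MeOH) gives 19.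

Further compounds

F1 | step 6 | [(S)-4-methyl-1-(prop-1-en-2-yl)cyclohex-3-en-1-yl]methanol | CC1=CC[C@@](CC1)(C(C)=C)CO
F2 | step 6 | (S)-4-methyl-1-(prop-1-en-2-yl)cyclohex-3-ene-1-carbaldehyde | CC1=CC[C@@](CC1)(C(C)=C)C=O
F3 | step 6 | (S)-1-[(S)-4-methyl-1-(prop-1-en-2-yl)cyclohex-3-en-1-yl]but-3-en-1-ol | CC1=CC[C@@](CC1)(C(C)=C)[C@@H](O)CC=C
F4 | step 6 | (1S,5S)-4,8-dimethylspiro[4.5]deca-3,7-dien-1-ol | CC1=CC[C@@]2(CC1)C(C)=CC[C@@H]2O
F5 | step 1 | ethyl (Z)-3-{[(R)-1-phenylethyl]amino}-2-(prop-2-en-1-yl)but-2-enoate | CCOC(=O)/C(CC=C)=C(C)\N[C@H](C)c1ccccc1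
F6 | step 1 | ethyl (S)-5-oxo-2-{1-[(R)-1-phenylethyl]iminoethyl}-2-(prop-2-en-1-yl)hexanoate | C=CC[C@@](CCC(C)=O)(C(C)=N[C@H](C)c1ccccc1)C(=O)OCC
F7 | step 7 | 3,10β-dimethyl-6αH-bicyclo[5.3.0]deca-2,7-dien-7-yl trifluoromethanesulfonate | O=S(=O)(OC1=CC[C@]2(C)CC=C(C)CC[C@@H]12)C(F)(F)F
F8 | step 7 | methyl 3,10β-dimethyl-6αH-bicyclo[5.3.0]deca-2,7-diene-7-carboxylate | COC(=O)C1=CC[C@]2(C)CC=C(C)CC[C@@H]12
F9 | step 7 | methyl 3,10β-dimethyl-6αH-bicyclo[5.3.0]dec-2-ene-7α-carboxylate | C1C=C(C)CC[C@H]2[C@H](C(=O)OC)CC[C@]12C
F10 | step 11 | 2α,3α-epoxy-7α-ethynyl-3,10β-dimethyl-6αH-bicyclo[5.3.0]decane | C1[C@@H]2O[C@]2(C)CC[C@H]2[C@H](C#C)CC[C@]12C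
F11 | step 11 | 7α-ethynyl-3,10β-dimethyl-2β-(phenylselanyl)-6αH-bicyclo[5.3.0]decan-3α-ol | C1[C@@H]([Se]c3ccccc3)[C@](C)(O)CC[C@H]2[C@H](C#C)CC[C@]12C
F12 | step 11 | 7α-ethynyl-3,10β-dimethyl-6αH-bicyclo[5.3.0]dec-1-en-3α-ol | C1=C[C@](C)(O)CC[C@H]2[C@H](C#C)CC[C@]12C
F13 | step 11 | 7α-ethynyl-3,10β-dimethyl-6αH-bicyclo[5.3.0]dec-2-en-1-one | O=C1C=C(C)CC[C@H]2[C@H](C#C)CC[C@]12C
F14 | step 13 | methyl (Z)-3-(1β-hydroxy-3,10β-dimethyl-6αH-bicyclo[5.3.0]dec-2-en-7α-yl)but-2-enoate | O[C@H]1C=C(C)CC[C@H]2[C@H](/C(C)=C\C(=O)OC)CC[C@]12C
F15 | step 13 | methyl (Z)-3-[3,10β-dimethyl-1α-(4-nitrobenzoyloxy)-6αH-bicyclo[5.3.0]dec-2-en-7α-yl]but-2-enoate | O=C(O[C@@H]1C=C(C)CC[C@H]2[C@H](/C(C)=C\C(=O)OC)CC[C@]12C)c1ccc(cc1)[N+](=O)[O-]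
A1 | alternative 1 | (R)-4-(tert-butyldimethylsilyloxy)-2-methylcyclopent-2-en-1-one | O=C1C[C@@H](O[Si](C)(C)C(C)(C)C)C=C1C
A2 | alternative 1 | (Z)-3-iodobut-2-enal | O=C/C=C(C)\I
A3 | alternative 1 | 4-(tert-butyldimethylsilyloxy)-2-[(Z)-1-hydroxy-3-iodobut-2-en-1-yl]-2-methyl-3-vinylcyclopentan-1-one (vinyl anti to the silyl ether, carbinol chain anti to vinyl, carbinol epimers) | O=C1C[C@@H](O[Si](C)(C)C(C)(C)C)[C@H](C=C)[C@@]1(C)C(O)/C=C(C)\I
A4 | alternative 2 | trans-fused six–seven bicyclic α-diazoketone (diazo carbon C7, C1 ketone as dioxolane, angular methyl on C10) | [N-]=[N+]=C1C(=O)CC[C@]2(C)C3(OCCO3)CCCC[C@@H]12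
A5 | alternative 2 | trans-fused hydroazulene C7 methyl ester, C1 ketone as dioxolane | COC(=O)[C@@H]1CC[C@]2(C)C3(OCCO3)CCCC[C@@H]12
A6 | alternative 3 | 3-chloro-3-methyl-6-(5-methylfuran-2-yl)-6-(2-methyl-1,3-dioxolan-2-yl)hexan-2-one (C7 as in the target, C10 unassigned) | CC(=O)C(C)(Cl)CC[C@@H](C1(C)OCCO1)c1ccc(C)o1
A7 | alternative 3 | oxygen-bridged tricyclic C1 ketone (8-oxabicyclo[3.2.1]octenone fused to the cyclopentane, C11 ketone as dioxolane) | O=C1C[C@@]2(C)C=C[C@@]3(O2)[C@H](C4(C)OCCO4)CC[C@]13C
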